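## Analysis of the target

Gnetucleistol F (26) is built on a 2,3-dihydro-1-benzofuran. Its benzo ring (ring A) carries a methoxy group at C7 and an (E)-2-(3,5-dihydroxyphenyl)ethenyl group (ring C) at C5; C2 carries a 4-hydroxy-3,5-dimethoxyphenyl group (ring B) and C3 a hydroxymethyl group. The only stereocentres are the neighbouring C2 and C3, which are (2R,3S), so ring B and the CH2OH group stand trans on the five-membered ring; the stilbene double bond is E. The trans arrangement is the more stable one, so the relative configuration is forgiving, but the absolute configuration of both centres has to be set by the synthesis. Three features are sensitive: the free phenols and the electron-rich stilbene are easily oxidised and exclude hydrogenation or hydrogenolysis; the benzylic C2–O1 bond para to the ring B phenol ionises under acid and can open through a para-quinone methide under base; and the three aryl methyl ethers forbid any late demethylation, so the free hydroxyl groups must travel as groups that come off without acid, strong base or reduction. The difficulty is to join three differently oxygenated arenes to a three-carbon chain with absolute control at two adjacent benzylic centres, and to keep the last steps mild. The plan rests on the pattern at C2 and C3: C2 carries ring B and the oxygen O1, C3 carries C3a of ring A and the CH2O carbon. This is what an (E)-3-oxyprop-1-enyl boron compound becomes when one aryl group is added to each alkene carbon and the boron on C2 is exchanged for oxygen; O1 can then be tied to C7a by displacing a fluoride that the C5 carboxyl group activates.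

## Retrosynthetic reasoning

**26 from 25.** The last operation is limited to deprotection. All four hydroxyl groups are carried as silyl ethers in 25, so one buffered fluoride treatment frees them. Fluoride leaves the methyl ethers, the stilbene and the benzylic ether alone, and no other transformation has to be run on the free polyphenol.

**25 from 19 and 24.** The stilbene C=C bond is cut. Ring C is symmetric and simple, so it is best brought in as a separate benzylic phosphonate 24, and a phosphonate olefination delivers the E geometry reliably. The forward reaction has to add the anion of 24 to aldehyde 19 and eliminate to the E alkene; 19 has no enolisable hydrogen next to the formyl group, so C2 and C3 are not at risk.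

**19 from 17 through 18.** The formyl group is traced back to a methyl ester by reduction and benzylic oxidation. The ester is wanted earlier for two reasons: it survives the organometallic chemistry of the key step, which an aldehyde would not, and it is the acceptor that activates the para fluoride for ring closure.

**17 from 16.** The O1–C7a bond is cut. This leaves an open-chain alcohol whose two stereocentres can be made on an acyclic system. Closing the ring at the arene carbon, and not at C2, means that no bond to a stereocentre is formed or broken. The forward reaction is an intramolecular aromatic substitution of fluoride by the C1 alkoxide of 16; it must not be overtaken by silyl transfer from the neighbouring primary oxygen, which is why that oxygen carries a triisopropylsilyl group and not a smaller silyl group.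

**16 from 15.** The C–O bond at the future C2 is traced back to a C–B bond. Oxidation of a secondary boronic ester goes with retention, so the configuration of 15 is carried over unchanged.

**15 from 6, 13 and 12 through 14.** This is the key disconnection. The future C3–C3a bond and the C2–ring B bond are cut in one operation, which divides the molecule into three fragments of similar size: the E-alkenyl boronic ester 6, the aryllithium 13 and the aryl triflate 12. Both stereocentres then arise together from a flat alkene. Their relative configuration follows from the alkene geometry and the anti course of the addition, and their absolute configuration from a chiral ligand on palladium. The forward reaction has to make the ring B aryl group migrate from boron to carbon within the ate complex 14 and must not hand a boron-bound group directly to palladium. For a β-substituted alkene this direct transfer is the expected side path when boron carries an ordinary, less shielded diol, so the hindered diol 4 is placed on boron. The C–F bond of 12 has to stay intact, and the bromide left over from making 13 has to be taken out of solution.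

**6 from 2 and 4 through 5; 2 from 1; 4 from 3.** The C–B bond of 6 comes from syn hydroboration of the silylated alkyne 2, which sets the E geometry; the first-formed catechol ester 5 is exchanged for diol 4. Alkyne 2 is the silyl ether of propargyl alcohol 1, and diol 4 comes from twofold methyl addition to dione 3.

**13 from 8; 8 from 7.** The C–Li bond of 13 is made by bromine–lithium exchange on 8. No directing group points to this position, so the halide is needed. Aryl bromide 8 is the silyl ether of the commercial bromophenol 7.

**12 from 11; 11 from 9 through 10.** The triflate oxygen of 12 is traced back to a C–H bond of the commercial benzoate 9. The hydrogen ortho to fluorine is the only one that is both unhindered and activated for iridium-catalysed borylation, and the boronate 10 is oxidised to phenol 11 in the same flask.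

**24 from 23, 22, 21 and 20.** The C–P bond comes from a Michaelis–Arbuzov reaction of benzylic bromide 23. The bromide comes from alcohol 22, which is obtained from the commercial triol 20 by exhaustive silylation to 21 and selective acid cleavage of the one alkyl silyl ether.

## Alternatives that were turned down

**Alternative 1:** The dihydrofuran ring is obtained by contracting a pyranone: the C3–C3a bond is made by a 1,2-shift of ring A. In the forward key step the (R)-flavanone A1 would be treated with the trivalent iodine oxidant A2, which is PhI(OAc)2, under strong acid in an orthoester solvent. The enol ether formed in situ is iodinated at C3, ring A moves from C4 to C3 as the iodine leaves, and the old C4 ends as the methyl ester of the trans dihydrobenzofuran A3.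

- For it: the reagents are cheap, the trans relationship follows from the mechanism, and no organolithium or air-sensitive catalyst is needed. The C5 bromide of A3 would let the stilbene be attached directly by a Heck reaction, which is shorter than the ester-to-aldehyde-to-olefination sequence of the chosen route; on this point the alternative is stronger.
- Against it: the rearrangement creates only the C3 centre relative to C2. The absolute configuration has to be built into A1 beforehand, and 2-aryl chromanones of this kind lose their configuration by reversible opening of the pyranone ring under the acidic conditions of the rearrangement. The oxidant A2 can also attack the trioxygenated ring B, which is why an acyl group has to deactivate its phenol. The ester of A3 still has to be reduced to CH2OH in the presence of that acyl group.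
- Comparison: the chosen strategy sets both centres in one catalytic event and never passes through an intermediate whose C2 centre is configurationally labile.

**Alternative 2:** The C2–C3 and O1–C2 bonds are both cut, so C2 arrives as a one-carbon unit carrying ring B. In the forward key step base would eliminate sulfinate from the phenol sulfone A4 to release the ortho-quinone methide A5 and would deprotonate the chiral sulfonium salt A6. The ylide carbon adds to the exocyclic carbon of A5, and the phenoxide displaces the sulfide to close the ring, giving A7.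

- For it: the ring and both stereocentres are formed in a single step from two fragments, the trans product is the expected one, and the bromide of A7 again allows a direct Heck reaction. In step count this is the shortest plan, and it is stronger than the chosen one on that point.
- Against it: A5 carries an sp3 carbon with hydrogens and a silyloxy group on its exocyclic position, so tautomerisation to a vinyl phenol and loss of silanolate compete with capture by the ylide. A6 is a benzylic sulfonium salt of a very electron-rich arene and can ionise before it is deprotonated. Absolute control depends on a stoichiometric chiral sulfide distinguishing the faces of a semi-stabilised ylide as it adds to a transient, flat acceptor, for which a 3-alkyl case of this kind offers little guidance.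
- Comparison: the chosen strategy relies on a stereospecific addition to an isolable E alkene under ligand control, which is an easier stereochemical problem to reason about. It pays for this with more steps after the coupling.

**Alternative 3:** The benzofuran is kept intact and dearomatised: the C3–CH2 and C2–ring B bonds are made across the C2=C3 bond of the heteroarene. In the forward key step the 2-lithiobenzofuran A8 and the ring B pinacol boronate A9 would form an ate complex. An allylpalladium electrophile, generated from allyl acetate A10 with a zerovalent palladium catalyst and a chiral diphosphine, attacks C3 while the aryl group shifts from boron to C2, giving A11.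

- For it: the O1–C7a bond exists from the start, so no aromatic substitution is needed. A8 comes from direct lithiation, so no halide is present to inhibit the catalyst. The acceptor is a 2-boryl heteroarene, not a β-substituted alkenyl boronate, so the direct-transfer problem of the chosen route does not arise. On these three points the alternative is at least as strong.
- Against it: C3 receives an allyl group, which has two carbons too many and must be cut down by alkene isomerisation, oxidative cleavage and reduction. C2 ends as a fully substituted carbon bearing boron, oxygen and ring B, so a further stereospecific protodeboronation at a tertiary, benzylic, oxygen-bearing centre is needed to install the C2 hydrogen. The aldehyde has to be carried as an acetal.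
- Comparison: the chosen strategy delivers the correct one-carbon oxygenated substituent at C3 and a hydrogen at C2 directly, so no stereochemically critical step follows the coupling except a retentive oxidation.

Key step: step 7

Remark on the chemistry: the sense of induction of the Mandyphos ligand with this ate complex is not derived here; the ligand enantiomer that leads to (1R,2S)-15 is assumed in step 7.

## Route

**Step 1**
Reactants: 1 propargyl alcohol
Product: 2 triisopropyl(prop-2-yn-1-yloxy)silane
Conditions: TIPSCl, imidazole, CH2Cl2, 0 °C to rt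
Reagents that add atoms: triisopropylsilyl chloride, CC(C)[Si](Cl)(C(C)C)C(C)C
Why: Standard silylation of a primary alcohol; the triisopropylsilyl group is chosen because it resists oxygen-to-oxygen migration in step 9 and leaves with the other silyl groups in step 17.

**Step 2**
Reactants: 3 acenaphthoquinone (acenaphthylene-1,2-dione)
Product: 4 cis-1,2-dimethyl-1,2-dihydroacenaphthylene-1,2-diol (meso "mac" diol)
Conditions: AlMe3 (3 equiv), toluene, 0 °C to rt; aq. HCl; recrystallisation
Reagents that add atoms: trimethylaluminium, C[Al](C)C
Why: Twofold 1,2-addition of methyl to the 1,2-dione; the second methyl should enter anti to the bulky aluminium alkoxide formed first, giving the cis diol, which is the only isomer that can chelate boron and is purified by crystallisation.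

**Step 3**
Reactants: 2 triisopropyl(prop-2-yn-1-yloxy)silane, 4 cis-1,2-dimethyl-1,2-dihydroacenaphthylene-1,2-diol
Product: 6 cyclic boronic ester of diol 4 with (E)-3-(triisopropylsilyloxy)prop-1-enylboronic acid [alkenyl B(mac)], via alkenyl catechol boronate 5 (not isolated)
Conditions: catecholborane (1.1 equiv), Cy2BH (10 mol %), THF, rt; then 4 (1.05 equiv), rt; chromatography
Reagents that add atoms: catecholborane, B1Oc2ccccc2O1
Why: Dialkylborane-catalysed hydroboration of a terminal alkyne is a syn, anti-Markovnikov addition and gives the E-alkenyl boronate; catechol esters exchange readily with aliphatic 1,2-diols, so diol 4 displaces catechol to give the hindered and robust ester 6.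

**Step 4**
Reactants: 7 4-bromo-2,6-dimethoxyphenol
Product: 8 (4-bromo-2,6-dimethoxyphenoxy)triisopropylsilane
Conditions: TIPSCl, imidazole, DMF, rt to 40 °C
Reagents that add atoms: triisopropylsilyl chloride, CC(C)[Si](Cl)(C(C)C)C(C)C
Why: Silylation of a hindered phenol; the aryl triisopropylsilyl ether withstands t-BuLi, KN(SiMe3)2, i-Bu2AlH and NaH, and because it is para to the future lithium no retro-Brook shift is possible.

**Step 5**
Reactants: 9 methyl 4-fluoro-3-methoxybenzoate
Product: 11 methyl 4-fluoro-3-hydroxy-5-methoxybenzoate, via aryl pinacol boronate 10 (not isolated)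
Conditions: B2pin2 (0.7 equiv), [Ir(OMe)(cod)]2 (1.5 mol %), 4,4'-di-tert-butyl-2,2'-bipyridine (3 mol %), THF, 80 °C; then Oxone (2KHSO5·KHSO4·K2SO4), acetone/H2O, rt
Reagents that add atoms: potassium peroxymonosulfate, [K+].[O-]S(=O)(=O)OO
Why: Iridium-catalysed C–H borylation follows sterics and C–H acidity: C2 is flanked by two substituents, C6 is ortho to the ester, and C5 is ortho only to the small, activating fluorine, so boron from B2pin2 should enter at C5 to give 10; one-pot oxidation of the aryl boronate with peroxymonosulfate then gives the phenol without hydrolysing the ester.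

**Step 6**
Reactants: 11 methyl 4-fluoro-3-hydroxy-5-methoxybenzoate
Product: 12 methyl 4-fluoro-3-methoxy-5-(trifluoromethylsulfonyloxy)benzoate
Conditions: Tf2O, pyridine, CH2Cl2, 0 °C
Reagents that add atoms: trifluoromethanesulfonic anhydride, O=S(=O)(OS(=O)(=O)C(F)(F)F)C(F)(F)F
Why: O-Sulfonylation of a phenol, the standard preparation of an aryl triflate.

**Step 7**
Reactants: 8 (4-bromo-2,6-dimethoxyphenoxy)triisopropylsilane, 6 alkenyl B(mac), 12 methyl 4-fluoro-3-methoxy-5-(trifluoromethylsulfonyloxy)benzoate
Product: 15 B(mac) ester of (1R,2S)-1-[3,5-dimethoxy-4-(triisopropylsilyloxy)phenyl]-2-[2-fluoro-3-methoxy-5-(methoxycarbonyl)phenyl]-3-(triisopropylsilyloxy)propylboronic acid, via aryllithium 13 (not isolated), via lithium boron ate complex 14 (not isolated)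
Conditions: 8, t-BuLi (2.0 equiv), Et2O, −78 °C; 6 (1.05 equiv), Et2O, −78 °C to rt; evaporate; 12 (1.1 equiv), Pd(OAc)2 (2 mol %), Mandyphos (2.4 mol %; a 1,1'-bis(diarylphosphino)ferrocene with two α-(dimethylamino)benzyl side arms, aryl = 4-methoxy-3,5-dimethylphenyl), KOTf (2 equiv), THF, 40–60 °C
Reagents that add atoms: none
Why: Bromine–lithium exchange on 8 gives 13, which adds to the vacant orbital of boron in 6 to give the four-coordinate ate complex 14. Zerovalent palladium, formed from Pd(OAc)2 and the diphosphine, inserts into the C–OTf bond of 12; because triflate does not bind, the resulting aryl complex of divalent palladium is cationic and takes up the alkene of 14. The bound alkene then triggers a 1,2-shift of the ring B aryl group from boron to C1 anti to the metal while palladium bonds C2, and reductive elimination with retention joins C2 to ring A (the future C3–C3a bond) and regenerates zerovalent palladium. The closest known reaction type is the enantioselective palladium-catalysed conjunctive cross-coupling of β-substituted alkenyl boron ate complexes with aryl triflates; no ring is closed in this step. Both new stereocentres come from the one alkene: their relative configuration is fixed stereospecifically by anti addition of the two aryl groups across the E double bond, which is the diastereomer that later gives the trans ring, and their absolute configuration by the alkene face that the Mandyphos–palladium fragment selects. The step needs the metallate shift to win over direct transfer of a boron-bound group to palladium (Suzuki-type coupling); this is secured by the hindered diol of 6, which shields the boron-bound oxygens, by the use of a triflate, and by KOTf, which removes as KBr the bromide left from the formation of 13. It also needs C–OTf to react in preference to C–F, which the inertness of aryl fluorides towards zerovalent palladium secures, and it needs 13 to be consumed before 12 is added so that the ester is not attacked, hence the slight excess of 6.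

**Step 8**
Reactants: 15 B(mac) ester of the (1R,2S)-propylboronic acid
Product: 16 (1R,2S)-1-[3,5-dimethoxy-4-(triisopropylsilyloxy)phenyl]-2-[2-fluoro-3-methoxy-5-(methoxycarbonyl)phenyl]-3-(triisopropylsilyloxy)propan-1-ol
Conditions: NaBO3·4H2O, THF/H2O (1:1), rt
Reagents that add atoms: sodium perborate (NaBO3·4H2O), [Na+].[Na+].O[B-]1(O)OO[B-](O)(O)OO1
Why: Perborate oxidation of a secondary boronic ester proceeds by 1,2-shift of carbon from boron to oxygen with retention, so C1 keeps its configuration; the mildly basic reagent spares the methyl ester, the aryl silyl ether and the activated fluoride.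

**Step 9**
Reactants: 16 (1R,2S)-fluoro alcohol
Product: 17 methyl (2R,3S)-2-[3,5-dimethoxy-4-(triisopropylsilyloxy)phenyl]-7-methoxy-3-[(triisopropylsilyloxy)methyl]-2,3-dihydro-1-benzofuran-5-carboxylate
Conditions: KN(SiMe3)2 (1.1 equiv), THF, −78 °C to rt
Reagents that add atoms: none
Why: Intramolecular nucleophilic aromatic substitution (addition–elimination): the potassium alkoxide attacks the fluorine-bearing carbon, activated by the para ester, in a five-membered closure that forms O1–C7a; neither stereocentre takes part, so the anti open-chain compound gives the trans ring, and the bulky silyl group on the primary oxygen is there to suppress 1,5-silyl transfer to the alkoxide.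

**Step 10**
Reactants: 17 dihydrobenzofuran methyl ester
Product: 18 {(2R,3S)-2-[3,5-dimethoxy-4-(triisopropylsilyloxy)phenyl]-7-methoxy-3-[(triisopropylsilyloxy)methyl]-2,3-dihydro-1-benzofuran-5-yl}methanol
Conditions: i-Bu2AlH (2.5 equiv), CH2Cl2, −78 °C; aqueous potassium sodium tartrate
Reagents that add atoms: none
Why: Hydride reduction of an aryl ester to the benzylic alcohol; silyl ethers and the benzylic ether are inert to i-Bu2AlH at low temperature.

**Step 11**
Reactants: 18 benzylic alcohol
Product: 19 (2R,3S)-2-[3,5-dimethoxy-4-(triisopropylsilyloxy)phenyl]-7-methoxy-3-[(triisopropylsilyloxy)methyl]-2,3-dihydro-1-benzofuran-5-carbaldehyde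
Conditions: MnO2 (excess), CH2Cl2, rt
Reagents that add atoms: none
Why: MnO2 oxidises benzylic alcohols selectively to aldehydes without over-oxidation, and no other hydroxyl group is free.

**Step 12**
Reactants: 20 3,5-dihydroxybenzyl alcohol
Product: 21 tert-butyl{[3,5-bis(tert-butyldimethylsilyloxy)phenyl]methoxy}dimethylsilane
Conditions: TBSCl (3.5 equiv), imidazole, DMF, rt
Reagents that add atoms: tert-butyldimethylsilyl chloride, CC(C)(C)[Si](C)(C)Cl
Why: Exhaustive silylation of two phenols and one primary alcohol, which avoids any need to discriminate between them at this stage.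

**Step 13**
Reactants: 21 tris(silyl) ether
Product: 22 [3,5-bis(tert-butyldimethylsilyloxy)phenyl]methanol
Conditions: camphorsulfonic acid (cat.), MeOH/CH2Cl2 (1:1), 0 °C
Reagents that add atoms: none
Why: Alkyl silyl ethers are cleaved by acid much faster than aryl silyl ethers, so catalytic acid in methanol should release only the benzylic alcohol.

**Step 14**
Reactants: 22 [3,5-bis(tert-butyldimethylsilyloxy)phenyl]methanol
Product: 23 1-(bromomethyl)-3,5-bis(tert-butyldimethylsilyloxy)benzene
Conditions: CBr4, PPh3, CH2Cl2, 0 °C
Reagents that add atoms: carbon tetrabromide, BrC(Br)(Br)Br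
Why: Appel bromination of a primary benzylic alcohol under neutral conditions that leave aryl silyl ethers intact.

**Step 15**
Reactants: 23 benzylic bromide
Product: 24 diethyl [3,5-bis(tert-butyldimethylsilyloxy)benzyl]phosphonate
Conditions: P(OEt)3 (neat), 120–130 °C
Reagents that add atoms: triethyl phosphite, CCOP(OCC)OCC
Why: Michaelis–Arbuzov reaction of a reactive benzylic bromide; the conditions are neutral and the volatile bromoethane leaves the mixture.

**Step 16**
Reactants: 19 dihydrobenzofuran aldehyde, 24 benzylic phosphonate
Product: 25 (2R,3S)-5-{(E)-2-[3,5-bis(tert-butyldimethylsilyloxy)phenyl]ethenyl}-2-[3,5-dimethoxy-4-(triisopropylsilyloxy)phenyl]-7-methoxy-3-[(triisopropylsilyloxy)methyl]-2,3-dihydro-1-benzofuran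
Conditions: NaH, 15-crown-5 (cat.), THF, 0 °C to rt
Reagents that add atoms: none
Why: Horner–Wadsworth–Emmons olefination of an aryl aldehyde with a benzylic phosphonate anion gives the E-stilbene through reversible addition and preferential collapse of the adduct leading to the E alkene; 19 has no enolisable hydrogen, so C2 and C3 are untouched.

**Step 17**
Reactants: 25 fully silylated stilbene
Product: 26 gnetucleistol F, 5-{(E)-2-[(2R,3S)-2-(4-hydroxy-3,5-dimethoxyphenyl)-3-(hydroxymethyl)-7-methoxy-2,3-dihydro-1-benzofuran-5-yl]ethenyl}benzene-1,3-diol
Conditions: Bu4NF (5 equiv), AcOH (5 equiv), THF, 0 °C to rt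
Reagents that add atoms: none
Why: Fluoride cleaves the Si–O bonds of the three aryl silyl ethers and the primary alkyl silyl ether; acetic acid buffers the phenoxides so that the C2–O1 bond para to the freed phenol is not opened, and methyl ethers and the alkene are inert.

## Compound list

1 | propargyl alcohol (prop-2-yn-1-ol) | C#CCO | starting material
2 | triisopropyl(prop-2-yn-1-yloxy)silane | C#CCO[Si](C(C)C)(C(C)C)C(C)C | intermediate
3 | acenaphthoquinone (acenaphthylene-1,2-dione) | O=C1C(=O)c2cccc3cccc1c23 | starting material
4 | cis-1,2-dimethyl-1,2-dihydroacenaphthylene-1,2-diol (meso) | O[C@]1(C)c2cccc3cccc(c23)[C@]1(C)O | intermediate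
5 | 2-[(E)-3-(triisopropylsilyloxy)prop-1-enyl]-1,3,2-benzodioxaborole | CC(C)[Si](OC/C=C/B1Oc2ccccc2O1)(C(C)C)C(C)C | intermediate
6 | cyclic boronic ester of diol 4 with (E)-3-(triisopropylsilyloxy)prop-1-enylboronic acid | CC(C)[Si](OC/C=C/B1O[C@]2(C)c3cccc4cccc(c34)[C@]2(C)O1)(C(C)C)C(C)C | intermediate
7 | 4-bromo-2,6-dimethoxyphenol | COc1cc(Br)cc(OC)c1O | starting material
8 | (4-bromo-2,6-dimethoxyphenoxy)triisopropylsilane | COc1cc(Br)cc(OC)c1O[Si](C(C)C)(C(C)C)C(C)C | intermediate
9 | methyl 4-fluoro-3-methoxybenzoate | COC(=O)c1ccc(F)c(OC)c1 | starting material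
10 | methyl 4-fluoro-3-methoxy-5-(4,4,5,5-tetramethyl-1,3,2-dioxaborolan-2-yl)benzoate | COC(=O)c1cc(OC)c(F)c(B2OC(C)(C)C(C)(C)O2)c1 | intermediate
11 | methyl 4-fluoro-3-hydroxy-5-methoxybenzoate | COC(=O)c1cc(OC)c(F)c(O)c1 | intermediate
12 | methyl 4-fluoro-3-methoxy-5-(trifluoromethylsulfonyloxy)benzoate | COC(=O)c1cc(OC)c(F)c(OS(=O)(=O)C(F)(F)F)c1 | intermediate
13 | [3,5-dimethoxy-4-(triisopropylsilyloxy)phenyl]lithium | [Li]c1cc(OC)c(O[Si](C(C)C)(C(C)C)C(C)C)c(OC)c1 | intermediate
14 | lithium ate complex of 6 with the aryl group of 13 on boron (configuration at boron not defined) | [Li+].COc1cc([B-]2(/C=C/CO[Si](C(C)C)(C(C)C)C(C)C)O[C@]3(C)c4cccc5cccc(c45)[C@]3(C)O2)cc(OC)c1O[Si](C(C)C)(C(C)C)C(C)C | intermediate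
15 | B(mac) ester of (1R,2S)-1-[3,5-dimethoxy-4-(triisopropylsilyloxy)phenyl]-2-[2-fluoro-3-methoxy-5-(methoxycarbonyl)phenyl]-3-(triisopropylsilyloxy)propylboronic acid | COc1cc([C@H](B2O[C@]3(C)c4cccc5cccc(c45)[C@]3(C)O2)[C@H](CO[Si](C(C)C)(C(C)C)C(C)C)c2cc(C(=O)OC)cc(OC)c2F)cc(OC)c1O[Si](C(C)C)(C(C)C)C(C)C | intermediate
16 | (1R,2S)-1-[3,5-dimethoxy-4-(triisopropylsilyloxy)phenyl]-2-[2-fluoro-3-methoxy-5-(methoxycarbonyl)phenyl]-3-(triisopropylsilyloxy)propan-1-ol | COc1cc([C@H](O)[C@H](CO[Si](C(C)C)(C(C)C)C(C)C)c2cc(C(=O)OC)cc(OC)c2F)cc(OC)c1O[Si](C(C)C)(C(C)C)C(C)C | intermediate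
17 | methyl (2R,3S)-2-[3,5-dimethoxy-4-(triisopropylsilyloxy)phenyl]-7-methoxy-3-[(triisopropylsilyloxy)methyl]-2,3-dihydro-1-benzofuran-5-carboxylate | COc1cc([C@@H]2Oc3c(OC)cc(C(=O)OC)cc3[C@H]2CO[Si](C(C)C)(C(C)C)C(C)C)cc(OC)c1O[Si](C(C)C)(C(C)C)C(C)C | intermediate
18 | {(2R,3S)-2-[3,5-dimethoxy-4-(triisopropylsilyloxy)phenyl]-7-methoxy-3-[(triisopropylsilyloxy)methyl]-2,3-dihydro-1-benzofuran-5-yl}methanol | COc1cc([C@@H]2Oc3c(OC)cc(CO)cc3[C@H]2CO[Si](C(C)C)(C(C)C)C(C)C)cc(OC)c1O[Si](C(C)C)(C(C)C)C(C)C | intermediate
19 | (2R,3S)-2-[3,5-dimethoxy-4-(triisopropylsilyloxy)phenyl]-7-methoxy-3-[(triisopropylsilyloxy)methyl]-2,3-dihydro-1-benzofuran-5-carbaldehyde | COc1cc([C@@H]2Oc3c(OC)cc(C=O)cc3[C@H]2CO[Si](C(C)C)(C(C)C)C(C)C)cc(OC)c1O[Si](C(C)C)(C(C)C)C(C)C | intermediate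
20 | 3,5-dihydroxybenzyl alcohol | OCc1cc(O)cc(O)c1 | starting material
21 | tert-butyl{[3,5-bis(tert-butyldimethylsilyloxy)phenyl]methoxy}dimethylsilane | CC(C)(C)[Si](C)(C)OCc1cc(O[Si](C)(C)C(C)(C)C)cc(O[Si](C)(C)C(C)(C)C)c1 | intermediate
22 | [3,5-bis(tert-butyldimethylsilyloxy)phenyl]methanol | OCc1cc(O[Si](C)(C)C(C)(C)C)cc(O[Si](C)(C)C(C)(C)C)c1 | intermediate
23 | 1-(bromomethyl)-3,5-bis(tert-butyldimethylsilyloxy)benzene | BrCc1cc(O[Si](C)(C)C(C)(C)C)cc(O[Si](C)(C)C(C)(C)C)c1 | intermediate
24 | diethyl [3,5-bis(tert-butyldimethylsilyloxy)benzyl]phosphonate | CCOP(=O)(OCC)Cc1cc(O[Si](C)(C)C(C)(C)C)cc(O[Si](C)(C)C(C)(C)C)c1 | intermediate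
25 | (2R,3S)-5-{(E)-2-[3,5-bis(tert-butyldimethylsilyloxy)phenyl]ethenyl}-2-[3,5-dimethoxy-4-(triisopropylsilyloxy)phenyl]-7-methoxy-3-[(triisopropylsilyloxy)methyl]-2,3-dihydro-1-benzofuran | COc1cc([C@@H]2Oc3c(OC)cc(/C=C/c4cc(O[Si](C)(C)C(C)(C)C)cc(O[Si](C)(C)C(C)(C)C)c4)cc3[C@H]2CO[Si](C(C)C)(C(C)C)C(C)C)cc(OC)c1O[Si](C(C)C)(C(C)C)C(C)C | intermediate
26 | gnetucleistol F, 5-{(E)-2-[(2R,3S)-2-(4-hydroxy-3,5-dimethoxyphenyl)-3-(hydroxymethyl)-7-methoxy-2,3-dihydro-1-benzofuran-5-yl]ethenyl}benzene-1,3-diol | COc1cc([C@@H]2Oc3c(OC)cc(/C=C/c4cc(O)cc(O)c4)cc3[C@H]2CO)cc(OC)c1O | target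

## Step count and least certain steps

Total: 17 steps. Longest linear sequence: 9 steps (steps 1, 3, 7, 8, 9, 10, 11, 16, 17, from propargyl alcohol 1; the branches from dione 3 through step 2 and from benzoate 9 through steps 5 and 6 are equally long).

**Step 7 (key step).**
- What may go wrong: direct transfer of the aryl or the alkenyl group from boron to palladium in place of the 1,2-shift. A β-substituted alkene binds the cationic palladium centre less well, and residual bromide would block the coordination site it needs. The allylic silyloxy group may also be lost by β-oxygen elimination from the alkylpalladium intermediate before reductive elimination. Facial selectivity may be too low with an ortho-fluorinated, electron-poor aryl group on palladium.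
- Fallback: 16 is built by an auxiliary-controlled syn-aldol reaction, setting out from 12 and 13 and returning at 16.
  - 13 is quenched with DMF to give 3,5-dimethoxy-4-(triisopropylsilyloxy)benzaldehyde F1.
  - 12 is coupled with the Reformatsky reagent BrZnCH2CO2t-Bu under Pd2(dba)3/XPhos catalysis (Negishi-type) to give methyl 3-(2-tert-butoxy-2-oxoethyl)-4-fluoro-5-methoxybenzoate F2. CF3CO2H converts it into 2-[2-fluoro-3-methoxy-5-(methoxycarbonyl)phenyl]acetic acid F3.
  - Acylation of (R)-4-benzyl-1,3-oxazolidin-2-one through the pivaloyl mixed anhydride (t-BuCOCl, Et3N, LiCl) gives methyl 3-{2-[(4R)-4-benzyl-2-oxo-1,3-oxazolidin-3-yl]-2-oxoethyl}-4-fluoro-5-methoxybenzoate F4.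
  - Its Z boron enolate (Bu2BOTf, i-Pr2NEt, CH2Cl2, −78 °C) adds to F1 in an Evans syn-aldol reaction to give methyl 3-{(2R,3R)-1-[(4R)-4-benzyl-2-oxo-1,3-oxazolidin-3-yl]-3-[3,5-dimethoxy-4-(triisopropylsilyloxy)phenyl]-3-hydroxy-1-oxopropan-2-yl}-4-fluoro-5-methoxybenzoate F5. Its (2R,3R) configuration corresponds to the (1R,2S) configuration of 16.
  - NaBH4 in THF/H2O removes the auxiliary reductively without reducing the methyl ester and gives (1R,2S)-1-[3,5-dimethoxy-4-(triisopropylsilyloxy)phenyl]-2-[2-fluoro-3-methoxy-5-(methoxycarbonyl)phenyl]propane-1,3-diol F6. TIPSCl and imidazole silylate the primary hydroxyl group selectively to give 16.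

**Step 9.**
- What may go wrong: slow substitution, because an ester is only a moderate para activator and the ortho methoxy group donates into the ring. Longer exposure to base then allows transfer of the silyl group from the primary oxygen to the alkoxide and closure through the wrong oxygen, or attack of the alkoxide on the ester.
- Fallback: the oxidation state is adjusted before the ring is closed, setting out from 16 and returning at 19 in the same number of steps. i-Bu2AlH reduces the ester of 16 to (1R,2S)-1-[3,5-dimethoxy-4-(triisopropylsilyloxy)phenyl]-2-[2-fluoro-5-(hydroxymethyl)-3-methoxyphenyl]-3-(triisopropylsilyloxy)propan-1-ol F7. TEMPO with PhI(OAc)2 oxidises the primary benzylic hydroxyl group selectively to give (1R,2S)-1-[3,5-dimethoxy-4-(triisopropylsilyloxy)phenyl]-2-(2-fluoro-5-formyl-3-methoxyphenyl)-3-(triisopropylsilyloxy)propan-1-ol F8. The formyl group, a stronger acceptor than the ester, now stands para to fluorine, and NaH in THF at 0 °C closes the ring to aldehyde 19.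

**Step 3.**
- What may go wrong: incomplete exchange of catechol for the hindered ditertiary diol 4, and erosion of regioselectivity in the hydroboration by the propargylic oxygen.
- Fallback: the boron ester is made through the isolable boronic acid, setting out from 2 and returning at 6. Hydroboration of 2 with pinacolborane and catalytic Cp2ZrHCl gives 4,4,5,5-tetramethyl-2-[(E)-3-(triisopropylsilyloxy)prop-1-enyl]-1,3,2-dioxaborolane F9. NaIO4 and NH4OAc in acetone/H2O cleave the pinacol ester to (E)-3-(triisopropylsilyloxy)prop-1-enylboronic acid F10, which is condensed with 4 over MgSO4 in CH2Cl2 to give 6.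

**Step 16.**
- What may go wrong: loss of the aryl silyl groups of 24 under the basic conditions. The phenoxides so formed lower the acidity of the benzylic position and stall the olefination; incomplete E selectivity is a lesser concern.
- Fallback: the stilbene is made by a Heck reaction, setting out from 19 and returning at 25. Wittig methylenation of 19 (Ph3PCH3Br, KOt-Bu, THF) gives (2R,3S)-2-[3,5-dimethoxy-4-(triisopropylsilyloxy)phenyl]-5-ethenyl-7-methoxy-3-[(triisopropylsilyloxy)methyl]-2,3-dihydro-1-benzofuran F11. It is coupled with 1,3-bis(tert-butyldimethylsilyloxy)-5-iodobenzene F12, made by bis-silylation of commercial 5-iodobenzene-1,3-diol, under Pd(OAc)2, P(o-tolyl)3 and Et3N in MeCN at 80 °C to give 25 as the E isomer.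

## Further compounds

F1 | step 7 | 3,5-dimethoxy-4-(triisopropylsilyloxy)benzaldehyde | COc1cc(C=O)cc(OC)c1O[Si](C(C)C)(C(C)C)C(C)C
F2 | step 7 | methyl 3-(2-tert-butoxy-2-oxoethyl)-4-fluoro-5-methoxybenzoate | COC(=O)c1cc(OC)c(F)c(CC(=O)OC(C)(C)C)c1
F3 | step 7 | 2-[2-fluoro-3-methoxy-5-(methoxycarbonyl)phenyl]acetic acid | COC(=O)c1cc(OC)c(F)c(CC(=O)O)c1
F4 | step 7 | methyl 3-{2-[(4R)-4-benzyl-2-oxo-1,3-oxazolidin-3-yl]-2-oxoethyl}-4-fluoro-5-methoxybenzoate | COC(=O)c1cc(OC)c(F)c(CC(=O)N2[C@H](Cc3ccccc3)COC2=O)c1
F5 | step 7 | methyl 3-{(2R,3R)-1-[(4R)-4-benzyl-2-oxo-1,3-oxazolidin-3-yl]-3-[3,5-dimethoxy-4-(triisopropylsilyloxy)phenyl]-3-hydroxy-1-oxopropan-2-yl}-4-fluoro-5-methoxybenzoate | COc1cc([C@H](O)[C@H](C(=O)N2[C@H](Cc3ccccc3)COC2=O)c2cc(C(=O)OC)cc(OC)c2F)cc(OC)c1O[Si](C(C)C)(C(C)C)C(C)C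
F6 | step 7 | (1R,2S)-1-[3,5-dimethoxy-4-(triisopropylsilyloxy)phenyl]-2-[2-fluoro-3-methoxy-5-(methoxycarbonyl)phenyl]propane-1,3-diol | COc1cc([C@H](O)[C@H](CO)c2cc(C(=O)OC)cc(OC)c2F)cc(OC)c1O[Si](C(C)C)(C(C)C)C(C)C
F7 | step 9 | (1R,2S)-1-[3,5-dimethoxy-4-(triisopropylsilyloxy)phenyl]-2-[2-fluoro-5-(hydroxymethyl)-3-methoxyphenyl]-3-(triisopropylsilyloxy)propan-1-ol | COc1cc([C@H](O)[C@H](CO[Si](C(C)C)(C(C)C)C(C)C)c2cc(CO)cc(OC)c2F)cc(OC)c1O[Si](C(C)C)(C(C)C)C(C)C
F8 | step 9 | (1R,2S)-1-[3,5-dimethoxy-4-(triisopropylsilyloxy)phenyl]-2-(2-fluoro-5-formyl-3-methoxyphenyl)-3-(triisopropylsilyloxy)propan-1-ol | COc1cc([C@H](O)[C@H](CO[Si](C(C)C)(C(C)C)C(C)C)c2cc(C=O)cc(OC)c2F)cc(OC)c1O[Si](C(C)C)(C(C)C)C(C)C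
F9 | step 3 | 4,4,5,5-tetramethyl-2-[(E)-3-(triisopropylsilyloxy)prop-1-enyl]-1,3,2-dioxaborolane | CC(C)[Si](OC/C=C/B1OC(C)(C)C(C)(C)O1)(C(C)C)C(C)C
F10 | step 3 | (E)-3-(triisopropylsilyloxy)prop-1-enylboronic acid | CC(C)[Si](OC/C=C/B(O)O)(C(C)C)C(C)C
F11 | step 16 | (2R,3S)-2-[3,5-dimethoxy-4-(triisopropylsilyloxy)phenyl]-5-ethenyl-7-methoxy-3-[(triisopropylsilyloxy)methyl]-2,3-dihydro-1-benzofuran | COc1cc([C@@H]2Oc3c(OC)cc(C=C)cc3[C@H]2CO[Si](C(C)C)(C(C)C)C(C)C)cc(OC)c1O[Si](C(C)C)(C(C)C)C(C)C
F12 | step 16 | 1,3-bis(tert-butyldimethylsilyloxy)-5-iodobenzene | CC(C)(C)[Si](C)(C)Oc1cc(I)cc(O[Si](C)(C)C(C)(C)C)c1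
A1 | alternative 1 | (R)-6-bromo-8-methoxy-2-(3,5-dimethoxy-4-pivaloyloxyphenyl)chroman-4-one | COc1cc([C@H]2CC(=O)c3cc(Br)cc(OC)c3O2)cc(OC)c1OC(=O)C(C)(C)C
A2 | alternative 1 | (diacetoxyiodo)benzene, PhI(OAc)2 | CC(=O)OI(OC(C)=O)c1ccccc1
A3 | alternative 1 | methyl (2R,3R)-5-bromo-7-methoxy-2-(3,5-dimethoxy-4-pivaloyloxyphenyl)-2,3-dihydro-1-benzofuran-3-carboxylate (trans) | COc1cc([C@@H]2Oc3c(OC)cc(Br)cc3[C@H]2C(=O)OC)cc(OC)c1OC(=O)C(C)(C)C
A4 | alternative 2 | 4-bromo-2-[2-(tert-butyldimethylsilyloxy)-1-(4-methylphenylsulfonyl)ethyl]-6-methoxyphenol (racemic) | COc1cc(Br)cc(C(CO[Si](C)(C)C(C)(C)C)S(=O)(=O)c2ccc(C)cc2)c1O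
A5 | alternative 2 | 4-bromo-6-[2-(tert-butyldimethylsilyloxy)ethylidene]-2-methoxycyclohexa-2,4-dien-1-one | COC1=CC(Br)=CC(=CCO[Si](C)(C)C(C)(C)C)C1=O
A6 | alternative 2 | (2R,5R)-1-[3,5-dimethoxy-4-(triisopropylsilyloxy)benzyl]-2,5-dimethylthiolan-1-ium trifluoromethanesulfonate (example of a chiral sulfonium salt) | C[C@@H]1CC[C@@H](C)[S+]1Cc1cc(OC)c(O[Si](C(C)C)(C(C)C)C(C)C)c(OC)c1.[O-]S(=O)(=O)C(F)(F)F
A7 | alternative 2 | (2R,3S)-5-bromo-3-[(tert-butyldimethylsilyloxy)methyl]-7-methoxy-2-[3,5-dimethoxy-4-(triisopropylsilyloxy)phenyl]-2,3-dihydro-1-benzofuran (trans) | COc1cc([C@@H]2Oc3c(OC)cc(Br)cc3[C@H]2CO[Si](C)(C)C(C)(C)C)cc(OC)c1O[Si](C(C)C)(C(C)C)C(C)C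
A8 | alternative 3 | [5-(1,3-dioxolan-2-yl)-7-methoxy-1-benzofuran-2-yl]lithium | [Li]c1cc2cc(C3OCCO3)cc(OC)c2o1
A9 | alternative 3 | 2-[3,5-dimethoxy-4-(triisopropylsilyloxy)phenyl]-4,4,5,5-tetramethyl-1,3,2-dioxaborolane | COc1cc(B2OC(C)(C)C(C)(C)O2)cc(OC)c1O[Si](C(C)C)(C(C)C)C(C)C
A10 | alternative 3 | allyl acetate | C=CCOC(C)=O
A11 | alternative 3 | 3-allyl-2-(4,4,5,5-tetramethyl-1,3,2-dioxaborolan-2-yl)-2-[3,5-dimethoxy-4-(triisopropylsilyloxy)phenyl]-5-(1,3-dioxolan-2-yl)-7-methoxy-2,3-dihydro-1-benzofuran, allyl trans to aryl | COc1cc([C@]2(B3OC(C)(C)C(C)(C)O3)Oc3c(OC)cc(C4OCCO4)cc3[C@H]2CC=C)cc(OC)c1O[Si](C(C)C)(C(C)C)C(C)C
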